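**Plan**

1. Retrosynthesis: the C4 ketone is traced back to a C4 methyl ether; ring C (the pyran ring) is then cut in one operation at C3–C4 and O1–C2, and the two prenyl C–C bonds at C6 and C8 are cut last.
2. Enabling feature: O1–C8a–C4a–C4 is a latent ortho-quinone methide (a 1-oxadiene) whose C4 end is stabilised by the para oxygen on C7 of ring A, and C2–C3 with the 4-oxygenated ring B is an electron-rich styrene.
3. Forward, ring A is completed first: 2,4-dihydroxybenzaldehyde is prenylated at both positions ortho to its 4-OH by two propargyl ether / semihydrogenation / Claisen cycles, and the 4-OH is then silylated.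
4. Ring C, the only ring formed, is closed by a chiral-acid-catalysed [4+2] union of this salicylaldehyde (as its methoxy ortho-quinone methide, made in the flask with trimethyl orthoformate) with 4-silyloxystyrene.
5. Stereochemistry: C2 (S), the only stereocentre of the target, is set in the cycloaddition by the chiral counteranion; the C4 centre formed alongside is erased when C4 becomes the carbonyl.
6. End game: exchange of C4–OMe for OH, oxidation to the ketone, buffered fluoride desilylation.

Key step: step 8

Assumption: the sense of induction of the chiral acid cannot be derived with certainty; the (R)-configured catalyst is taken to lead to the (2S,4S) adduct, and its equally accessible (S)-enantiomer would be used in the same way if the opposite sense were found.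

**Route**

Step 1
Reactants: 1 2,4-dihydroxybenzaldehyde; 2 3-chloro-3-methylbut-1-yne
Product: 3 2-hydroxy-4-(2-methylbut-3-yn-2-yloxy)benzaldehyde
Conditions: 2 (1.5 equiv), DBU (1.5 equiv), CuCl2·2H2O (1 mol%), MeCN, 0 °C to rt
Reagents that add atoms: none
Why: Copper-catalysed O-alkylation of a phenol with a tertiary propargylic chloride (through the copper acetylide and its allenylidene-type cation) should etherify only the more acidic 4-OH, because the 2-OH is held in a hydrogen bond to the aldehyde.

Step 2
Reactants: 3 2-hydroxy-4-(2-methylbut-3-yn-2-yloxy)benzaldehyde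
Product: 4 2-hydroxy-4-(2-methylbut-3-en-2-yloxy)benzaldehyde
Conditions: H2 (1 atm), Pd/CaCO3 poisoned with Pb(OAc)2, quinoline, EtOAc, rt
Reagents that add atoms: none
Why: Lindlar semihydrogenation should stop at the terminal alkene on the poisoned catalyst and leave the aryl aldehyde and the ether untouched.

Step 3
Reactants: 4 2-hydroxy-4-(2-methylbut-3-en-2-yloxy)benzaldehyde
Product: 6 2,4-dihydroxy-3-(3-methylbut-2-enyl)benzaldehyde, via Claisen dienone 5 (not isolated)
Conditions: PhNEt2, 150 °C
Reagents that add atoms: none
Why: Aromatic Claisen rearrangement ([3,3] shift, then enolisation of the dienone) turns the 1,1-dimethylallyl ether into a linear prenyl group at C3, the ortho position favoured by bond fixation in the chelated salicylaldehyde; any C5 isomer would converge at compound 10 after the second cycle.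

Step 4
Reactants: 6 2,4-dihydroxy-3-(3-methylbut-2-enyl)benzaldehyde; 2 3-chloro-3-methylbut-1-yne
Product: 7 2-hydroxy-3-(3-methylbut-2-enyl)-4-(2-methylbut-3-yn-2-yloxy)benzaldehyde
Conditions: 2 (1.5 equiv), DBU (1.5 equiv), CuCl2·2H2O (1 mol%), MeCN, 0 °C to rt
Reagents that add atoms: none
Why: The same copper-catalysed O-propargylation as in step 1 should again select the 4-OH, which remains the only non-chelated and the more acidic phenol although it now has one prenyl neighbour.

Step 5
Reactants: 7 2-hydroxy-3-(3-methylbut-2-enyl)-4-(2-methylbut-3-yn-2-yloxy)benzaldehyde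
Product: 8 2-hydroxy-3-(3-methylbut-2-enyl)-4-(2-methylbut-3-en-2-yloxy)benzaldehyde
Conditions: H2 (1 atm), Pd/CaCO3 poisoned with Pb(OAc)2, quinoline, EtOAc, rt
Reagents that add atoms: none
Why: Lindlar semihydrogenation reduces the terminal alkyne far faster than the trisubstituted prenyl alkene, so only the triple bond should react.

Step 6
Reactants: 8 2-hydroxy-3-(3-methylbut-2-enyl)-4-(2-methylbut-3-en-2-yloxy)benzaldehyde
Product: 10 2,4-dihydroxy-3,5-bis(3-methylbut-2-enyl)benzaldehyde, via second Claisen dienone 9 (not isolated)
Conditions: PhNEt2, 150 °C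
Reagents that add atoms: none
Why: The aromatic Claisen rearrangement can only end at C5, the one free ortho position, because migration to the substituted C3 gives a dienone that cannot enolise and reverts.

Step 7
Reactants: 10 2,4-dihydroxy-3,5-bis(3-methylbut-2-enyl)benzaldehyde
Product: 11 4-(tert-butyldimethylsilyloxy)-2-hydroxy-3,5-bis(3-methylbut-2-enyl)benzaldehyde
Conditions: TBSCl (1.05 equiv), imidazole, DMF, 0 °C to rt
Reagents that add atoms: tert-butyldimethylsilyl chloride, CC(C)(C)[Si](C)(C)Cl
Why: Silyl ether formation should take place at the free 4-OH and not at the 2-OH, which is deactivated by its hydrogen bond to the aldehyde and shielded by the formyl and prenyl groups.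

Step 8
Reactants: 11 4-(tert-butyldimethylsilyloxy)-2-hydroxy-3,5-bis(3-methylbut-2-enyl)benzaldehyde; 12 4-(tert-butyldimethylsilyloxy)styrene
Product: 15 (2S,4S)-7-(tert-butyldimethylsilyloxy)-2-[4-(tert-butyldimethylsilyloxy)phenyl]-4-methoxy-6,8-bis(3-methylbut-2-enyl)chromane, via dimethyl acetal 13 (not isolated), via methoxy ortho-quinone methide 14 (not isolated)
Conditions: HC(OMe)3 (1.5 equiv), (R)-3,3'-bis(2,4,6-triisopropylphenyl)-1,1'-binaphthyl-2,2'-diyl N-triflylphosphoramide (5 mol%), 5 Å molecular sieves, toluene, 0 °C; then 12 (3 equiv, slow addition), −40 °C; Et3N quench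
Reagents that add atoms: trimethyl orthoformate, COC(OC)OC
Why: Proposed new method: trimethyl orthoformate turns the aldehyde into dimethyl acetal 13, which the strong chiral acid ionises to the O-methyl oxocarbenium ion (the protonated form of methoxy ortho-quinone methide 14), held as a contact ion pair with the phosphoramide anion and hydrogen-bonded through the phenol; the styrene CH2 carbon attacks the benzylic carbon (C3–C4) and the para-silyloxybenzyl cation developing at C2 is captured by the phenol oxygen (O1–C2). The closest known reaction types are the cycloaddition of alkoxy ortho-quinone methides from salicylaldehyde acetals with styrenes under achiral acids and the chiral phosphoric acid or N-triflylphosphoramide catalysed cycloadditions of ortho-quinone methides generated from ortho-hydroxybenzyl alcohols, and the new element is their combination with absolute control. Ring C closes by an asynchronous inverse-demand oxa-[4+2] cycloaddition, which in its stepwise limit is a 6-exo-trig capture of the benzylic cation by oxygen. C4 is set by the anion shielding one face of the oxocarbenium ion and C2 is set within the same ion pair by an endo, chair-like closure that places the aryl group cis to the methoxy group, so the catalyst fixes the absolute configuration and the cis preference relays it to C2; the cis adduct is purified at this stage so that no trans isomer with the opposite C2 sense is carried forward. The step needs regio-, chemo- and face selectivity: polarity matching (nucleophilic styrene terminus to electrophilic C4, oxygen to the cation-stabilising benzylic carbon) secures the 2-aryl isomer, the unhindered electron-rich styrene used in excess should outcompete the trisubstituted prenyl alkenes, neither of which sits ortho to the reacting carbon, and low temperature together with sieves that take up methanol should keep the acid from adding the phenol across its neighbouring prenyl group or oligomerising the styrene.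

Step 9
Reactants: 15 (2S,4S)-7-(tert-butyldimethylsilyloxy)-2-[4-(tert-butyldimethylsilyloxy)phenyl]-4-methoxy-6,8-bis(3-methylbut-2-enyl)chromane
Product: 16 (2S)-7-(tert-butyldimethylsilyloxy)-2-[4-(tert-butyldimethylsilyloxy)phenyl]-6,8-bis(3-methylbut-2-enyl)chroman-4-ol (C4 epimers)
Conditions: 0.1 M HCl, THF/H2O (3:1), 0 °C to rt
Reagents that add atoms: water, O
Why: Acid-catalysed SN1 solvolysis should exchange the methoxy group for hydroxyl, since C4 is a benzylic carbon with ortho and para oxygen donors and ionises under dilute acid, whereas the aryl silyl ethers and the singly activated C2–O1 bond should hold; the C4 configuration is of no consequence.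

Step 10
Reactants: 16 (2S)-7-(tert-butyldimethylsilyloxy)-2-[4-(tert-butyldimethylsilyloxy)phenyl]-6,8-bis(3-methylbut-2-enyl)chroman-4-ol (C4 epimers)
Product: 17 (2S)-7-(tert-butyldimethylsilyloxy)-2-[4-(tert-butyldimethylsilyloxy)phenyl]-6,8-bis(3-methylbut-2-enyl)chroman-4-one
Conditions: Dess–Martin periodinane, pyridine, CH2Cl2, 0 °C to rt
Reagents that add atoms: none
Why: Dess–Martin oxidation of the secondary benzylic alcohol under pyridine buffer should give the ketone from both C4 epimers without touching the prenyl alkenes, the silyl ethers or the C2 stereocentre.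

Step 11
Reactants: 17 (2S)-7-(tert-butyldimethylsilyloxy)-2-[4-(tert-butyldimethylsilyloxy)phenyl]-6,8-bis(3-methylbut-2-enyl)chroman-4-one
Product: 18 (2S)-7-hydroxy-2-(4-hydroxyphenyl)-6,8-bis(3-methylbut-2-enyl)chroman-4-one
Conditions: TBAF (3 equiv), AcOH (3 equiv), THF, 0 °C to rt
Reagents that add atoms: none
Why: Fluoride-mediated desilylation should cleave both aryl silyl ethers, and the acetic acid buffer keeps the medium from becoming basic enough to open the flavanone by a retro-oxa-Michael reaction, so C2 should remain (S).

**Compound list**

1 | 2,4-dihydroxybenzaldehyde | O=Cc1ccc(O)cc1O | starting material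
2 | 3-chloro-3-methylbut-1-yne | CC(C)(Cl)C#C | starting material
3 | 2-hydroxy-4-(2-methylbut-3-yn-2-yloxy)benzaldehyde | O=Cc1ccc(OC(C)(C)C#C)cc1O | intermediate
4 | 2-hydroxy-4-(2-methylbut-3-en-2-yloxy)benzaldehyde | O=Cc1ccc(OC(C)(C)C=C)cc1O | intermediate
5 | 2-hydroxy-3-(3-methylbut-2-enyl)-4-oxocyclohexa-1,5-diene-1-carbaldehyde (racemic Claisen dienone, not isolated) | O=CC1=C(O)C(CC=C(C)C)C(=O)C=C1 | intermediate
6 | 2,4-dihydroxy-3-(3-methylbut-2-enyl)benzaldehyde | O=Cc1ccc(O)c(CC=C(C)C)c1O | intermediate
7 | 2-hydroxy-3-(3-methylbut-2-enyl)-4-(2-methylbut-3-yn-2-yloxy)benzaldehyde | O=Cc1ccc(OC(C)(C)C#C)c(CC=C(C)C)c1O | intermediate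
8 | 2-hydroxy-3-(3-methylbut-2-enyl)-4-(2-methylbut-3-en-2-yloxy)benzaldehyde | O=Cc1ccc(OC(C)(C)C=C)c(CC=C(C)C)c1O | intermediate
9 | 6-hydroxy-3,5-bis(3-methylbut-2-enyl)-4-oxocyclohexa-1,5-diene-1-carbaldehyde (racemic second Claisen dienone, not isolated) | O=CC1=CC(CC=C(C)C)C(=O)C(CC=C(C)C)=C1O | intermediate
10 | 2,4-dihydroxy-3,5-bis(3-methylbut-2-enyl)benzaldehyde | O=Cc1cc(CC=C(C)C)c(O)c(CC=C(C)C)c1O | intermediate
11 | 4-(tert-butyldimethylsilyloxy)-2-hydroxy-3,5-bis(3-methylbut-2-enyl)benzaldehyde | O=Cc1cc(CC=C(C)C)c(O[Si](C)(C)C(C)(C)C)c(CC=C(C)C)c1O | intermediate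
12 | 4-(tert-butyldimethylsilyloxy)styrene | C=Cc1ccc(O[Si](C)(C)C(C)(C)C)cc1 | starting material
13 | 3-(tert-butyldimethylsilyloxy)-6-(dimethoxymethyl)-2,4-bis(3-methylbut-2-enyl)phenol (dimethyl acetal of 11, not isolated) | COC(OC)c1cc(CC=C(C)C)c(O[Si](C)(C)C(C)(C)C)c(CC=C(C)C)c1O | intermediate
14 | (E)-3-(tert-butyldimethylsilyloxy)-6-(methoxymethylidene)-2,4-bis(3-methylbut-2-enyl)cyclohexa-2,4-dien-1-one (methoxy ortho-quinone methide, reacting as its protonated oxocarbenium form, not isolated) | CO/C=C1\C=C(CC=C(C)C)C(O[Si](C)(C)C(C)(C)C)=C(CC=C(C)C)C1=O | intermediate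
15 | (2S,4S)-7-(tert-butyldimethylsilyloxy)-2-[4-(tert-butyldimethylsilyloxy)phenyl]-4-methoxy-6,8-bis(3-methylbut-2-enyl)chromane (2,4-cis) | CC(C)=CCc1cc2c(c(CC=C(C)C)c1O[Si](C)(C)C(C)(C)C)O[C@H](c1ccc(O[Si](C)(C)C(C)(C)C)cc1)C[C@@H]2OC | intermediate
16 | (2S)-7-(tert-butyldimethylsilyloxy)-2-[4-(tert-butyldimethylsilyloxy)phenyl]-6,8-bis(3-methylbut-2-enyl)chroman-4-ol (mixture of C4 epimers) | CC(C)=CCc1cc2c(c(CC=C(C)C)c1O[Si](C)(C)C(C)(C)C)O[C@H](c1ccc(O[Si](C)(C)C(C)(C)C)cc1)CC2O | intermediate
17 | (2S)-7-(tert-butyldimethylsilyloxy)-2-[4-(tert-butyldimethylsilyloxy)phenyl]-6,8-bis(3-methylbut-2-enyl)chroman-4-one | CC(C)=CCc1cc2c(c(CC=C(C)C)c1O[Si](C)(C)C(C)(C)C)O[C@H](c1ccc(O[Si](C)(C)C(C)(C)C)cc1)CC2=O | intermediate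
18 | (2S)-7-hydroxy-2-(4-hydroxyphenyl)-6,8-bis(3-methylbut-2-enyl)chroman-4-one | CC(C)=CCc1cc2c(c(CC=C(C)C)c1O)O[C@H](c1ccc(O)cc1)CC2=O | target

**Step count**

Total step count: 11.
Longest linear sequence: 11 steps, from 1 to 18; chloride 2 is purchased and enters at steps 1 and 4, and styrene 12 is purchased and enters at step 8.

**Steps most likely to fail**

Step 8 (proposed new method). The chiral anion may discriminate poorly between the two faces of the oxocarbenium ion, above all if part of the reaction runs through an unpaired cation. The acid may also consume the styrene by oligomerisation or add the phenol across its neighbouring prenyl group. Fallback: setting out from 11 and 12, the cycloaddition would be run in its established racemic form with trimethyl orthoformate and a catalytic achiral acid (Sc(OTf)3 or CF3SO3H, CH2Cl2, −20 °C). It would pass through the same intermediates 13 and 14 and should give the cis adduct as the racemate, that is 15 together with its enantiomer (2R,4R)-7-(tert-butyldimethylsilyloxy)-2-[4-(tert-butyldimethylsilyloxy)phenyl]-4-methoxy-6,8-bis(3-methylbut-2-enyl)chromane F1. Preparative chromatography on a chiral stationary phase (cellulose tris(3,5-dimethylphenylcarbamate)) would then separate the two, and the route is rejoined at 15.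

Step 9. The C4 cation may lose the C3 proton and give the flav-3-ene instead of taking up water. Prolonged acid may also begin to ionise the C2–O1 bond and erode the configuration, or cleave a silyl ether. Fallback: setting out from 15, the C4–H bond would be oxidised directly with DDQ in CH2Cl2/pH 7 phosphate buffer at 0 °C. Hydride abstraction from the α-methoxy, doubly oxygen-activated benzylic position, addition of water and loss of methanol from the hemiketal should give the ketone under neutral conditions; the prenyl CH2 groups lack the α-oxygen and should react more slowly. No new compound arises on this path (F0), and the route is rejoined at 17.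

Step 11. Base-induced retro-oxa-Michael opening of the flavanone to the 2'-hydroxychalcone and reclosure would racemise C2, and the hindered C7 silyl ether between the two prenyl groups may be cleaved only slowly, which prolongs exposure. Fallback: the order of the last operations would be changed. Setting out from 16, both silyl ethers would be removed with TBAF/AcOH in THF while C4 is still an alcohol, so that no ring-opening pathway exists, giving (2S)-2-(4-hydroxyphenyl)-6,8-bis(3-methylbut-2-enyl)chromane-4,7-diol F2 as C4 epimers. Chemoselective oxidation of its activated benzylic alcohol with activated MnO2 (acetone, rt), a reagent that oxidises hydroxy-substituted benzylic alcohols without phenol protection, should then give the target, so the route is rejoined at 18.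

**Further compounds**

F1 | step 8 | (2R,4R)-7-(tert-butyldimethylsilyloxy)-2-[4-(tert-butyldimethylsilyloxy)phenyl]-4-methoxy-6,8-bis(3-methylbut-2-enyl)chromane | CC(C)=CCc1cc2c(c(CC=C(C)C)c1O[Si](C)(C)C(C)(C)C)O[C@@H](c1ccc(O[Si](C)(C)C(C)(C)C)cc1)C[C@H]2OC
F0 | step 9 | none | none
F2 | step 11 | (2S)-2-(4-hydroxyphenyl)-6,8-bis(3-methylbut-2-enyl)chromane-4,7-diol (mixture of C4 epimers) | CC(C)=CCc1cc2c(c(CC=C(C)C)c1O)O[C@H](c1ccc(O)cc1)CC2O
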